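## The problem

The target 32 is an 11-oxatricyclo[4.3.2.0^{1,5}]undecan-10-one: a cyclopentane and a bromocyclohexane share the C1–C5 bond, and a γ-lactone bridges the quaternary C1 (lactone carbonyl C10) to the methyl-bearing C6 (O11). A CH2 group at C4 links this core to ring A, a 4-bromo-1-hydroxy-3,3-dimethylcyclohexyl unit. There are seven stereocentres: five contiguous ones in the core (C1, C4, C5, C6, C9) and two in ring A (C1′, C4′). The core centres can relay: C4, as an allylic stereocentre in an open chain, can direct the ring-fusion carbon C5; a chair transition state and the lactone bridge then fix C1 and C6; the locked chair finally directs the equatorial bromide at C9. Ring A is too remote to be controlled from the core, so it must be brought in as an enantiopure fragment, and its carbinol centre is set at the moment of union. Both bromides are secondary and neopentylic: they cannot be made by substitution, and they are at risk with strong base and reducing metals. The hindered lactone and the tertiary alcohol (dehydration) also limit late chemistry. The key step rests on C1: it carries the lactone carbonyl and is flanked by C9, so with C9 as a ketone C1 is the α-carbon of a β-keto ester. Its radical can add to a C5=C6 alkene, and the cation left at C6 can be captured by the ester.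

## Retrosynthesis

**Union of the fragments.** The CH2–C1′ bond of 32 is cut to give the core iodide 25 and (S)-4-bromo-3,3-dimethylcyclohexanone 29. This is the only cut that divides the molecule into two pieces of similar size and removes ring A with both of its heteroatoms in place. The forward step needs an organometallic from 25 that spares the lactone and the bromides, and equatorial attack on 29, anti to the axial methyl group, in the chair with equatorial bromine.

**Ring A ketone.** Ketone 29 is traced to the exocyclic enol ether 28, to bromolactone 27 and to 5-methylhex-4-enoic acid 26. The bromide stereocentre is set by a catalytic enantioselective bromolactonisation, which avoids substitution at a neopentyl carbon. The ring oxygen is then exchanged for CH2 by methylenation and a [1,3] oxygen-to-carbon shift that runs through a bromonium ion and therefore keeps the configuration. A direct bromonium carbocyclisation onto an enol was set aside, because electrophilic bromine would attack the enol first.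

**Core bromide.** Iodide 25 comes from silyl ether 23, and the C9–Br bond of 23 from alkenyl bromide 22 by hydrogen-atom-transfer hydrogenation. Against reduction of the ketone and displacement (neopentyl, not feasible), this uses the locked chair: the α-bromo radical takes hydrogen axially and bromine ends equatorial. The alkenyl bromide 17 is made from ketone 15 through enol triflate 16.

**Cyclopentane.** The C2–C3 bond of 22 is opened to the diene 20 (ring-closing metathesis to 21, then diimide reduction). The vinyl group on C1 of 20 comes from the silyloxymethyl group of 17 through alcohol 18 and aldehyde 19. The ketone is converted to the alkenyl bromide before the aldehyde is unveiled, since a formyl group on a carbon flanked by ketone and lactone would be lost by deformylation.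

**Key disconnection.** In 15 the C1–C8 bond (ring fusion) and the C5–O6 bond are cut together, giving the acyclic β-keto ester 14. One step forms a cyclohexanone, a γ-lactone, a quaternary carbon and three stereocentres. The forward reaction needs 6-endo addition through a chair, attack on the alkene face chosen by the allylic stereocentre, and capture of the tertiary cation by the axial ester.

**β-Keto ester.** Ester 14 is cut between C3 and C2 to aldehyde 10 and ethyl 3-silyloxypropanoate 12 (aldol to 13, then oxidation). This brings in the silyloxymethyl group with the ester, and avoids hydroxymethylation of a β-keto ester, which tends to run twice or to dehydrate.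

**(E)-Alkene and allylic stereocentre.** Aldehyde 10 comes from ester 9, and 9 from allylic alcohol 7 and triethyl orthoacetate 8 by a Johnson–Claisen rearrangement that sets the (E)-trisubstituted alkene. A 2-vinyl-3-silyloxypropanal would be the most direct source of 7, but it is a β,γ-unsaturated aldehyde and configurationally labile. The stereocentre is therefore set by an Evans aldol of crotonyl imide 3 with methacrolein 4 (to 5), followed by reduction to diol 6 and silylation. Imide 3 comes from oxazolidinone 1 and acid chloride 2.

## Roads not taken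

**Alternative 1:** The cyclopentane bond between the ring-fusion CH and the carbon that will bear the side chain is cut. Forward, a photochemical Wolff rearrangement contracts a six-membered ring and water traps the ketene to give acid A1.
- Merits: A1 already holds the lactone, the bromide and all ring atoms of the core, and its carboxyl group is the one-carbon handle for ring A. After its key step this road is shorter than the chosen one, which still needs about ten steps to reach iodide 25.
- Weak points: the contraction builds none of the hard features. The quaternary carbon, the lactone and the neopentyl bromide must all be in place beforehand. The C–Br bond is exposed to ultraviolet light. The new CH centre is set only by protonation of the ketene hydrate.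
- Comparison: the chosen plan sets against the shorter endgame a key step that makes the quaternary carbon, the ring fusion and the lactone from an open chain.

**Alternative 2:** The bond between the quaternary carbon and the CHBr carbon is cut. Forward, an Ireland–Claisen rearrangement through a boat transition state gives acid A2.
- Merits: the quaternary centre and the C–Br centre form together, and the bromide configuration is transferred from alkene geometry. In certainty of the C–Br configuration this is at least as good as a radical hydrogenation.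
- Weak points: A2 is an allylic bromide, prone to ionisation, allylic displacement and loss on hydrogenation of the neighbouring alkene. The enolisation needs strong base next to a bromoalkene. Four stereocentres, one of them a tertiary silyl ether, must be set before the key step.
- Comparison: the chosen plan sets against the transferred configuration a saturated bromide that is made only after all base and olefin chemistry at the core is done.

**Alternative 3:** The bond between the quaternary carbon and the cyclopentane CH2 is cut. Forward, N-bromosuccinimide triggers a semipinacol ring contraction that gives aldehyde A3.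
- Merits: one cheap reagent forms the quaternary carbon, the C–Br bond and an aldehyde, and the bromide is introduced without a separate step; in this respect it is better than the chosen plan.
- Weak points: the bromonium face and the choice of migrating ring bond must both be controlled. A3 still lacks the cyclohexane and the lactone, and these would have to be closed with a β-bromo aldehyde in the molecule, under conditions that invite elimination.
- Comparison: the chosen plan forms one C–C bond as well, but closes two rings in that step and carries no bromide through ring construction.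

Key step: step 10

## Route

Remarks on the chemistry: 14 is used as the mixture of C2 epimers, since this centre becomes planar in the manganese enolate. In step 21 the catalyst antipode is the one that delivers the (S)-bromide.

Step 1
Reactants: 1 (R)-4-benzyl-1,3-oxazolidin-2-one; 2 (E)-but-2-enoyl chloride
Product: 3 (R)-4-benzyl-3-[(E)-but-2-enoyl]-1,3-oxazolidin-2-one
Conditions: n-BuLi, THF, −78 °C; then 2, −78 → 0 °C
Reagents that add atoms: none
Why: N-Acylation of the lithiated oxazolidinone, the standard way to the crotonyl imide; no stereocentre is formed.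

Step 2
Reactants: 3 (R)-4-benzyl-3-[(E)-but-2-enoyl]-1,3-oxazolidin-2-one; 4 2-methylprop-2-enal
Product: 5 (4R)-4-benzyl-3-[(2R,3R)-2-ethenyl-3-hydroxy-4-methylpent-4-enoyl]-1,3-oxazolidin-2-one
Conditions: n-Bu2BOTf, Et3N, CH2Cl2, −78 → 0 °C; then 4, −78 → 0 °C; H2O2, MeOH, pH 7 buffer
Reagents that add atoms: none
Why: Evans syn-aldol of a crotonyl imide: γ-deprotonation gives the boron dienolate, which reacts at its α-carbon through a closed chair transition state on the face away from the benzyl group. This sets the vinyl-bearing carbon (2R), the future C4 of the core; the carbinol centre is consumed in step 5.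

Step 3
Reactants: 5 (4R)-4-benzyl-3-[(2R,3R)-2-ethenyl-3-hydroxy-4-methylpent-4-enoyl]-1,3-oxazolidin-2-one
Product: 6 (2S,3R)-2-ethenyl-4-methylpent-4-ene-1,3-diol
Conditions: LiBH4, MeOH (1 equiv), THF, 0 °C
Reagents that add atoms: none
Why: Reductive cleavage of the imide to the primary alcohol; the auxiliary is set free for re-use and the α-centre is not enolised by the borohydride.

Step 4
Reactants: 6 (2S,3R)-2-ethenyl-4-methylpent-4-ene-1,3-diol
Product: 7 (3R,4S)-4-{[(tert-butyldiphenylsilyl)oxy]methyl}-2-methylhexa-1,5-dien-3-ol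
Conditions: TBDPSCl, imidazole, CH2Cl2, 0 °C
Reagents that add atoms: tert-butyl(chloro)diphenylsilane, CC(C)(C)[Si](Cl)(c1ccccc1)c1ccccc1
Why: Selective silylation of the primary hydroxyl with a bulky silyl chloride; the large, weakly nucleophilic silyl ether is also the group that shields one alkene face in step 10.

Step 5
Reactants: 7 (3R,4S)-4-{[(tert-butyldiphenylsilyl)oxy]methyl}-2-methylhexa-1,5-dien-3-ol; 8 triethyl orthoacetate
Product: 9 ethyl (4E,6R)-6-{[(tert-butyldiphenylsilyl)oxy]methyl}-4-methylocta-4,7-dienoate
Conditions: EtCO2H (cat.), 140 °C, EtOH distilled off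
Reagents that add atoms: none
Why: Johnson–Claisen rearrangement through a chair transition state with the branched carbinol substituent equatorial, which gives the (E)-trisubstituted alkene. The carbinol stereocentre becomes the alkene CH; the allylic stereocentre is not touched.

Step 6
Reactants: 9 ethyl (4E,6R)-6-{[(tert-butyldiphenylsilyl)oxy]methyl}-4-methylocta-4,7-dienoate
Product: 10 (4E,6R)-6-{[(tert-butyldiphenylsilyl)oxy]methyl}-4-methylocta-4,7-dienal
Conditions: i-Bu2AlH, CH2Cl2, −78 °C; Rochelle salt
Reagents that add atoms: none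
Why: Partial reduction of the ester at low temperature stops at the aluminium hemiacetal, which gives the aldehyde on work-up.

Step 7
Reactants: 11 ethyl 3-hydroxypropanoate
Product: 12 ethyl 3-[(tert-butyldimethylsilyl)oxy]propanoate
Conditions: TBSCl, imidazole, DMF, 23 °C
Reagents that add atoms: tert-butyl(chloro)dimethylsilane, CC(C)(C)[Si](C)(C)Cl
Why: Routine silylation of a primary alcohol.

Step 8
Reactants: 10 (4E,6R)-6-{[(tert-butyldiphenylsilyl)oxy]methyl}-4-methylocta-4,7-dienal; 12 ethyl 3-[(tert-butyldimethylsilyl)oxy]propanoate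
Product: 13 ethyl (6E,8R)-2-{[(tert-butyldimethylsilyl)oxy]methyl}-8-{[(tert-butyldiphenylsilyl)oxy]methyl}-3-hydroxy-6-methyldeca-6,9-dienoate (mixture at C2 and C3)
Conditions: LiN(i-Pr)2, THF, −78 °C (12); then 10, −78 °C; aq. NH4Cl at −78 °C
Reagents that add atoms: none
Why: Aldol addition of the lithium ester enolate, kept at −78 °C so that loss of silanolate from the β-silyloxy enolate stays slow. Both new centres are removed or made planar in steps 9 and 10, so their configuration does not matter.

Step 9
Reactants: 13 ethyl (6E,8R)-2-{[(tert-butyldimethylsilyl)oxy]methyl}-8-{[(tert-butyldiphenylsilyl)oxy]methyl}-3-hydroxy-6-methyldeca-6,9-dienoate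
Product: 14 ethyl (6E,8R)-2-{[(tert-butyldimethylsilyl)oxy]methyl}-8-{[(tert-butyldiphenylsilyl)oxy]methyl}-6-methyl-3-oxodeca-6,9-dienoate (C2 epimers)
Conditions: Dess–Martin periodinane, NaHCO3, CH2Cl2, 0 → 23 °C
Reagents that add atoms: none
Why: Buffered Dess–Martin oxidation of the β-hydroxy ester gives the β-keto ester without base strong enough to eliminate the β-silyloxy group.

Step 10
Reactants: 14 ethyl (6E,8R)-2-{[(tert-butyldimethylsilyl)oxy]methyl}-8-{[(tert-butyldiphenylsilyl)oxy]methyl}-6-methyl-3-oxodeca-6,9-dienoate
Product: 15 (1S,5R,8S)-8-[(2R)-1-[(tert-butyldiphenylsilyl)oxy]but-3-en-2-yl]-1-{[(tert-butyldimethylsilyl)oxy]methyl}-5-methyl-6-oxabicyclo[3.2.1]octane-2,7-dione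
Conditions: Mn(OAc)3·2H2O (2.5 equiv), degassed AcOH, 25 → 40 °C
Reagents that add atoms: none
Why: Mn(OAc)3 forms the trivalent manganese enolate of the β-keto ester, which loses divalent manganese to give the electrophilic radical at C2. This radical adds 6-endo to the CH terminus of the (E)-trisubstituted alkene through a chair with the ketone in the ring, closing the cyclohexanone and leaving a tertiary radical. A second equivalent of trivalent manganese oxidises that radical to the cation, which the axial ester carbonyl, 1,3-diaxial to it, captures in a five-membered closure; acetate removes the ethyl group and the γ-lactone results. The closest known reaction type is the Mn(OAc)3 oxidative free-radical cyclisation of unsaturated β-keto esters, including lactone formation from tertiary cations. C8 is set by the chair and the (E)-geometry (side chain equatorial) and, in the absolute sense, by the allylic stereocentre: with its C–H bond eclipsing the alkene to avoid 1,3-allylic strain with the vinylic methyl, the radical enters on the face flanked by the small vinyl group, anti to the CH2OTBDPS group. C1 follows because only the chair with axial ester and equatorial CH2OTBS can lactonise, and C5 is fixed by the cis bridge. The step needs 6-endo over 5-exo addition, which the ketone in the chain and the tertiary radical secure, and lactone closure faster than proton loss, which the proximity of the ester and the absence of divalent copper favour.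

Step 11
Reactants: 15 (1S,5R,8S)-8-[(2R)-1-[(tert-butyldiphenylsilyl)oxy]but-3-en-2-yl]-1-{[(tert-butyldimethylsilyl)oxy]methyl}-5-methyl-6-oxabicyclo[3.2.1]octane-2,7-dione
Product: 16 (1S,5R,8S)-8-[(2R)-1-[(tert-butyldiphenylsilyl)oxy]but-3-en-2-yl]-1-{[(tert-butyldimethylsilyl)oxy]methyl}-5-methyl-7-oxo-6-oxabicyclo[3.2.1]oct-2-en-2-yl trifluoromethanesulfonate
Conditions: KN(SiMe3)2, THF, −78 °C; PhNTf2, −78 → 0 °C
Reagents that add atoms: N-phenylbis(trifluoromethanesulfonimide), FC(F)(F)S(=O)(=O)N(c1ccccc1)S(=O)(=O)C(F)(F)F
Why: The ketone can enolise only towards C3, because C1 is quaternary, so enol triflate formation is regiochemically unambiguous; the lactone has no α-hydrogen.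

Step 12
Reactants: 16 (1S,5R,8S)-8-[(2R)-1-[(tert-butyldiphenylsilyl)oxy]but-3-en-2-yl]-1-{[(tert-butyldimethylsilyl)oxy]methyl}-5-methyl-7-oxo-6-oxabicyclo[3.2.1]oct-2-en-2-yl trifluoromethanesulfonate
Product: 17 (1R,5R,8S)-2-bromo-8-[(2R)-1-[(tert-butyldiphenylsilyl)oxy]but-3-en-2-yl]-1-{[(tert-butyldimethylsilyl)oxy]methyl}-5-methyl-6-oxabicyclo[3.2.1]oct-2-en-7-one
Conditions: Ni(OAc)2·4H2O (10 mol %), 1,5-cyclooctadiene, Zn (20 mol %), LiBr, DMA/THF, 23 °C
Reagents that add atoms: lithium bromide, [Li+].[Br-]
Why: Nickel-catalysed conversion of an enol triflate into the alkenyl bromide: zerovalent nickel inserts into the C–OTf bond, triflate is exchanged for bromide and C–Br reductive elimination follows. The room-temperature conditions tolerate silyl ethers, the lactone and the terminal alkene.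

Step 13
Reactants: 17 (1R,5R,8S)-2-bromo-8-[(2R)-1-[(tert-butyldiphenylsilyl)oxy]but-3-en-2-yl]-1-{[(tert-butyldimethylsilyl)oxy]methyl}-5-methyl-6-oxabicyclo[3.2.1]oct-2-en-7-one
Product: 18 (1R,5R,8S)-2-bromo-8-[(2R)-1-[(tert-butyldiphenylsilyl)oxy]but-3-en-2-yl]-1-(hydroxymethyl)-5-methyl-6-oxabicyclo[3.2.1]oct-2-en-7-one
Conditions: camphorsulfonic acid (cat.), MeOH/CH2Cl2, 0 → 23 °C
Reagents that add atoms: none
Why: Acid-catalysed methanolysis removes a primary tert-butyldimethylsilyl ether much faster than a tert-butyldiphenylsilyl ether. The hindered lactone does not transesterify, and the alcohol cannot translactonise because that would give a β-lactone.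

Step 14
Reactants: 18 (1R,5R,8S)-2-bromo-8-[(2R)-1-[(tert-butyldiphenylsilyl)oxy]but-3-en-2-yl]-1-(hydroxymethyl)-5-methyl-6-oxabicyclo[3.2.1]oct-2-en-7-one
Product: 19 (1R,5R,8S)-2-bromo-8-[(2R)-1-[(tert-butyldiphenylsilyl)oxy]but-3-en-2-yl]-5-methyl-7-oxo-6-oxabicyclo[3.2.1]oct-2-ene-1-carbaldehyde
Conditions: Dess–Martin periodinane, NaHCO3, CH2Cl2, 0 °C
Reagents that add atoms: none
Why: Oxidation of a neopentyl alcohol to a non-enolisable aldehyde; the ketone is already masked as the alkenyl bromide, so the aldehyde is not a tricarbonyl prone to deformylation.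

Step 15
Reactants: 19 (1R,5R,8S)-2-bromo-8-[(2R)-1-[(tert-butyldiphenylsilyl)oxy]but-3-en-2-yl]-5-methyl-7-oxo-6-oxabicyclo[3.2.1]oct-2-ene-1-carbaldehyde
Product: 20 (1S,5R,8S)-2-bromo-8-[(2R)-1-[(tert-butyldiphenylsilyl)oxy]but-3-en-2-yl]-1-ethenyl-5-methyl-6-oxabicyclo[3.2.1]oct-2-en-7-one
Conditions: Ph3PCH3Br, KN(SiMe3)2, THF, 0 °C; then 19, −78 → 0 °C
Reagents that add atoms: methyltriphenylphosphonium bromide, C[P+](c1ccccc1)(c1ccccc1)c1ccccc1.[Br-]
Why: Wittig methylenation; the small, salt-free ylide reacts with hindered aldehydes, and the aldehyde cannot epimerise.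

Step 16
Reactants: 20 (1S,5R,8S)-2-bromo-8-[(2R)-1-[(tert-butyldiphenylsilyl)oxy]but-3-en-2-yl]-1-ethenyl-5-methyl-6-oxabicyclo[3.2.1]oct-2-en-7-one
Product: 21 (1S,4R,5S,6R)-9-bromo-4-{[(tert-butyldiphenylsilyl)oxy]methyl}-6-methyl-11-oxatricyclo[4.3.2.0^{1,5}]undeca-2,8-dien-10-one
Conditions: second-generation Grubbs catalyst (5 mol %), CH2Cl2, 40 °C
Reagents that add atoms: none
Why: Ring-closing metathesis of the two vinyl groups gives the cyclopentene, which is cis-fused to the lactone ring and therefore unstrained. The catalyst loads on the less hindered vinyl group; the trisubstituted bromoalkene does not take part.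

Step 17
Reactants: 21 (1S,4R,5S,6R)-9-bromo-4-{[(tert-butyldiphenylsilyl)oxy]methyl}-6-methyl-11-oxatricyclo[4.3.2.0^{1,5}]undeca-2,8-dien-10-one
Product: 22 (1S,4R,5S,6R)-9-bromo-4-{[(tert-butyldiphenylsilyl)oxy]methyl}-6-methyl-11-oxatricyclo[4.3.2.0^{1,5}]undec-8-en-10-one
Conditions: 2-nitrobenzenesulfonyl hydrazide, Et3N, CH2Cl2, 23 °C
Reagents that add atoms: none
Why: Diimide reduces the strained cis-disubstituted cyclopentene and leaves the trisubstituted bromoalkene and the C–Br bond alone, which a palladium-catalysed hydrogenation would not.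

Step 18
Reactants: 22 (1S,4R,5S,6R)-9-bromo-4-{[(tert-butyldiphenylsilyl)oxy]methyl}-6-methyl-11-oxatricyclo[4.3.2.0^{1,5}]undec-8-en-10-one
Product: 23 (1S,4R,5S,6R,9S)-9-bromo-4-{[(tert-butyldiphenylsilyl)oxy]methyl}-6-methyl-11-oxatricyclo[4.3.2.0^{1,5}]undecan-10-one
Conditions: Mn(dpm)3 (10 mol %), PhSiH3, t-BuOOH, i-PrOH, 23 °C
Reagents that add atoms: none
Why: Hydrogen-atom-transfer hydrogenation of a bromoalkene: the manganese hydride gives hydrogen to C8 and the α-bromo radical at C9 keeps its bromine. The second hydrogen enters axially, on the face away from the lactone carbonyl, in the chair locked by the lactone bridge, so bromine ends equatorial (9S).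

Step 19
Reactants: 23 (1S,4R,5S,6R,9S)-9-bromo-4-{[(tert-butyldiphenylsilyl)oxy]methyl}-6-methyl-11-oxatricyclo[4.3.2.0^{1,5}]undecan-10-one
Product: 24 (1S,4R,5S,6R,9S)-9-bromo-4-(hydroxymethyl)-6-methyl-11-oxatricyclo[4.3.2.0^{1,5}]undecan-10-one
Conditions: Bu4NF, AcOH, THF, 0 → 23 °C
Reagents that add atoms: none
Why: Buffered fluoride desilylation; the equatorial bromide has no anti-periplanar hydrogen for elimination, and the hydroxymethyl group is trans to the lactone carbonyl on the cyclopentane and cannot translactonise.

Step 20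
Reactants: 24 (1S,4R,5S,6R,9S)-9-bromo-4-(hydroxymethyl)-6-methyl-11-oxatricyclo[4.3.2.0^{1,5}]undecan-10-one
Product: 25 (1S,4R,5S,6R,9S)-9-bromo-4-(iodomethyl)-6-methyl-11-oxatricyclo[4.3.2.0^{1,5}]undecan-10-one
Conditions: I2, PPh3, imidazole, CH2Cl2, 0 → 23 °C
Reagents that add atoms: iodine, II
Why: Appel-type iodination of a primary alcohol under neutral conditions.

Step 21
Reactants: 26 5-methylhex-4-enoic acid
Product: 27 (5S)-5-bromo-6,6-dimethyloxan-2-one
Conditions: 2,4,4,6-tetrabromocyclohexa-2,5-dienone, chiral BINOL-derived amidine–phenol catalyst (10 mol %), PhMe/CH2Cl2, −50 °C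
Reagents that add atoms: 2,4,4,6-tetrabromocyclohexa-2,5-dien-1-one, BrC1=CC(Br)(Br)C=C(Br)C1=O
Why: Catalytic enantioselective 6-endo bromolactonisation: the carboxylate opens the catalyst-bound bromonium ion at the tertiary carbon, so bromine ends on the secondary carbon. The configuration there is set by the catalyst.

Step 22
Reactants: 27 (5S)-5-bromo-6,6-dimethyloxan-2-one
Product: 28 (3S)-3-bromo-2,2-dimethyl-6-methylideneoxane
Conditions: Cp2TiMe2, PhMe, 65 °C, dark
Reagents that add atoms: dimethyltitanocene, C[Ti](C)(C1C=CC=C1)C1C=CC=C1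
Why: Petasis methylenation of a lactone carbonyl gives the exocyclic enol ether; the titanium carbene does not touch the secondary bromide and no alkoxide is formed next to it.

Step 23
Reactants: 28 (3S)-3-bromo-2,2-dimethyl-6-methylideneoxane
Product: 29 (4S)-4-bromo-3,3-dimethylcyclohexan-1-one
Conditions: Me3SiOTf (20 mol %), CH2Cl2, −78 → −40 °C
Reagents that add atoms: none
Why: Proposed new method: Me3SiOTf silylates the enol ether oxygen and the tertiary C–O bond ionises with help from the anti-periplanar equatorial bromine (bromonium ion); the silyl enol ether so released attacks the tertiary carbon with its CH2 terminus in a six-membered closure and returns the silyl cation, and since bromine never leaves its carbon the (S) configuration is kept. The closest known reaction types are the Petasis–Ferrier [1,3] oxygen-to-carbon rearrangement of cyclic enol acetals and the Lewis-acid α-tert-alkylation of silyl enol ethers.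

Step 24
Reactants: 25 (1S,4R,5S,6R,9S)-9-bromo-4-(iodomethyl)-6-methyl-11-oxatricyclo[4.3.2.0^{1,5}]undecan-10-one; 29 (4S)-4-bromo-3,3-dimethylcyclohexan-1-one
Product: 32 (1S,4S,5S,6R,9S)-9-bromo-4-{[(1S,4S)-4-bromo-1-hydroxy-3,3-dimethylcyclohexyl]methyl}-6-methyl-11-oxatricyclo[4.3.2.0^{1,5}]undecan-10-one, via primary alkyllithium 30 (not isolated), via alkylcerium dichloride 31 (not isolated)
Conditions: t-BuLi (2.1 equiv), Et2O/pentane, −78 °C; CeCl3, THF, −78 °C; then 29, −78 → −40 °C; aq. NH4Cl
Reagents that add atoms: none
Why: Iodine–lithium exchange at a primary iodide is faster at −78 °C than attack of t-BuLi on the hindered lactone or on the secondary bromide, and the organocerium reagent adds to the ketone without enolising it. The reagent should enter equatorially, anti to the axial methyl group at C3, in the chair with equatorial bromine; this puts the hydroxyl axial and cis to bromine, as in 32.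

## Compound list

1 | (R)-4-benzyl-1,3-oxazolidin-2-one | O=C1N[C@H](Cc2ccccc2)CO1 | starting material
2 | (E)-but-2-enoyl chloride | C/C=C/C(Cl)=O | starting material
3 | (R)-4-benzyl-3-[(E)-but-2-enoyl]-1,3-oxazolidin-2-one | C/C=C/C(=O)N1[C@H](Cc2ccccc2)COC1=O | intermediate
4 | 2-methylprop-2-enal (methacrolein) | CC(=C)C=O | starting material
5 | (4R)-4-benzyl-3-[(2R,3R)-2-ethenyl-3-hydroxy-4-methylpent-4-enoyl]-1,3-oxazolidin-2-one | O=C1OC[C@@H](Cc2ccccc2)N1C(=O)[C@H](C=C)[C@@H](O)C(C)=C | intermediate
6 | (2S,3R)-2-ethenyl-4-methylpent-4-ene-1,3-diol | OC[C@H](C=C)[C@@H](O)C(C)=C | intermediate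
7 | (3R,4S)-4-{[(tert-butyldiphenylsilyl)oxy]methyl}-2-methylhexa-1,5-dien-3-ol | CC(C)(C)[Si](c1ccccc1)(c1ccccc1)OC[C@H](C=C)[C@@H](O)C(C)=C | intermediate
8 | triethyl orthoacetate (1,1,1-triethoxyethane) | CCOC(C)(OCC)OCC | starting material
9 | ethyl (4E,6R)-6-{[(tert-butyldiphenylsilyl)oxy]methyl}-4-methylocta-4,7-dienoate | CCOC(=O)CC/C(C)=C/[C@H](CO[Si](c1ccccc1)(c1ccccc1)C(C)(C)C)C=C | intermediate
10 | (4E,6R)-6-{[(tert-butyldiphenylsilyl)oxy]methyl}-4-methylocta-4,7-dienal | O=CCC/C(C)=C/[C@H](CO[Si](c1ccccc1)(c1ccccc1)C(C)(C)C)C=C | intermediate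
11 | ethyl 3-hydroxypropanoate | CCOC(=O)CCO | starting material
12 | ethyl 3-[(tert-butyldimethylsilyl)oxy]propanoate | CCOC(=O)CCO[Si](C)(C)C(C)(C)C | intermediate
13 | ethyl (6E,8R)-2-{[(tert-butyldimethylsilyl)oxy]methyl}-8-{[(tert-butyldiphenylsilyl)oxy]methyl}-3-hydroxy-6-methyldeca-6,9-dienoate (mixture at C2 and C3) | CCOC(=O)C(CO[Si](C)(C)C(C)(C)C)C(O)CC/C(C)=C/[C@H](CO[Si](c1ccccc1)(c1ccccc1)C(C)(C)C)C=C | intermediate
14 | ethyl (6E,8R)-2-{[(tert-butyldimethylsilyl)oxy]methyl}-8-{[(tert-butyldiphenylsilyl)oxy]methyl}-6-methyl-3-oxodeca-6,9-dienoate (C2 epimers) | CCOC(=O)C(CO[Si](C)(C)C(C)(C)C)C(=O)CC/C(C)=C/[C@H](CO[Si](c1ccccc1)(c1ccccc1)C(C)(C)C)C=C | intermediate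
15 | (1S,5R,8S)-8-[(2R)-1-[(tert-butyldiphenylsilyl)oxy]but-3-en-2-yl]-1-{[(tert-butyldimethylsilyl)oxy]methyl}-5-methyl-6-oxabicyclo[3.2.1]octane-2,7-dione | CC(C)(C)[Si](C)(C)OC[C@]12C(=O)O[C@](C)(CCC1=O)[C@H]2[C@H](CO[Si](c3ccccc3)(c3ccccc3)C(C)(C)C)C=C | intermediate
16 | (1S,5R,8S)-8-[(2R)-1-[(tert-butyldiphenylsilyl)oxy]but-3-en-2-yl]-1-{[(tert-butyldimethylsilyl)oxy]methyl}-5-methyl-7-oxo-6-oxabicyclo[3.2.1]oct-2-en-2-yl trifluoromethanesulfonate | CC(C)(C)[Si](C)(C)OC[C@]12C(=O)O[C@](C)(CC=C1OS(=O)(=O)C(F)(F)F)[C@H]2[C@H](CO[Si](c3ccccc3)(c3ccccc3)C(C)(C)C)C=C | intermediate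
17 | (1R,5R,8S)-2-bromo-8-[(2R)-1-[(tert-butyldiphenylsilyl)oxy]but-3-en-2-yl]-1-{[(tert-butyldimethylsilyl)oxy]methyl}-5-methyl-6-oxabicyclo[3.2.1]oct-2-en-7-one | CC(C)(C)[Si](C)(C)OC[C@]12C(=O)O[C@](C)(CC=C1Br)[C@H]2[C@H](CO[Si](c3ccccc3)(c3ccccc3)C(C)(C)C)C=C | intermediate
18 | (1R,5R,8S)-2-bromo-8-[(2R)-1-[(tert-butyldiphenylsilyl)oxy]but-3-en-2-yl]-1-(hydroxymethyl)-5-methyl-6-oxabicyclo[3.2.1]oct-2-en-7-one | OC[C@]12C(=O)O[C@](C)(CC=C1Br)[C@H]2[C@H](CO[Si](c3ccccc3)(c3ccccc3)C(C)(C)C)C=C | intermediate
19 | (1R,5R,8S)-2-bromo-8-[(2R)-1-[(tert-butyldiphenylsilyl)oxy]but-3-en-2-yl]-5-methyl-7-oxo-6-oxabicyclo[3.2.1]oct-2-ene-1-carbaldehyde | O=C[C@]12C(=O)O[C@](C)(CC=C1Br)[C@H]2[C@H](CO[Si](c3ccccc3)(c3ccccc3)C(C)(C)C)C=C | intermediate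
20 | (1S,5R,8S)-2-bromo-8-[(2R)-1-[(tert-butyldiphenylsilyl)oxy]but-3-en-2-yl]-1-ethenyl-5-methyl-6-oxabicyclo[3.2.1]oct-2-en-7-one | C=C[C@]12C(=O)O[C@](C)(CC=C1Br)[C@H]2[C@H](CO[Si](c3ccccc3)(c3ccccc3)C(C)(C)C)C=C | intermediate
21 | (1S,4R,5S,6R)-9-bromo-4-{[(tert-butyldiphenylsilyl)oxy]methyl}-6-methyl-11-oxatricyclo[4.3.2.0^{1,5}]undeca-2,8-dien-10-one | CC(C)(C)[Si](c1ccccc1)(c1ccccc1)OC[C@@H]2C=C[C@]34C(=O)O[C@](C)(CC=C3Br)[C@@H]24 | intermediate
22 | (1S,4R,5S,6R)-9-bromo-4-{[(tert-butyldiphenylsilyl)oxy]methyl}-6-methyl-11-oxatricyclo[4.3.2.0^{1,5}]undec-8-en-10-one | CC(C)(C)[Si](c1ccccc1)(c1ccccc1)OC[C@@H]2CC[C@]34C(=O)O[C@](C)(CC=C3Br)[C@@H]24 | intermediate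
23 | (1S,4R,5S,6R,9S)-9-bromo-4-{[(tert-butyldiphenylsilyl)oxy]methyl}-6-methyl-11-oxatricyclo[4.3.2.0^{1,5}]undecan-10-one | CC(C)(C)[Si](c1ccccc1)(c1ccccc1)OC[C@@H]2CC[C@]34C(=O)O[C@](C)(CC[C@@H]3Br)[C@@H]24 | intermediate
24 | (1S,4R,5S,6R,9S)-9-bromo-4-(hydroxymethyl)-6-methyl-11-oxatricyclo[4.3.2.0^{1,5}]undecan-10-one | OC[C@@H]1CC[C@]23C(=O)O[C@](C)(CC[C@@H]2Br)[C@@H]13 | intermediate
25 | (1S,4R,5S,6R,9S)-9-bromo-4-(iodomethyl)-6-methyl-11-oxatricyclo[4.3.2.0^{1,5}]undecan-10-one | IC[C@@H]1CC[C@]23C(=O)O[C@](C)(CC[C@@H]2Br)[C@@H]13 | intermediate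
26 | 5-methylhex-4-enoic acid | CC(C)=CCCC(=O)O | starting material
27 | (5S)-5-bromo-6,6-dimethyloxan-2-one | CC1(C)OC(=O)CC[C@@H]1Br | intermediate
28 | (3S)-3-bromo-2,2-dimethyl-6-methylideneoxane | CC1(C)OC(=C)CC[C@@H]1Br | intermediate
29 | (4S)-4-bromo-3,3-dimethylcyclohexan-1-one | CC1(C)CC(=O)CC[C@@H]1Br | intermediate
30 | primary alkyllithium from 25 (lithium in place of iodine) | [Li]C[C@@H]1CC[C@]23C(=O)O[C@](C)(CC[C@@H]2Br)[C@@H]13 | intermediate (not isolated)
31 | alkylcerium dichloride from 30 | Cl[Ce](Cl)C[C@@H]1CC[C@]23C(=O)O[C@](C)(CC[C@@H]2Br)[C@@H]13 | intermediate (not isolated)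
32 | (1S,4S,5S,6R,9S)-9-bromo-4-{[(1S,4S)-4-bromo-1-hydroxy-3,3-dimethylcyclohexyl]methyl}-6-methyl-11-oxatricyclo[4.3.2.0^{1,5}]undecan-10-one | CC1(C)C[C@@](O)(C[C@@H]2CC[C@]34C(=O)O[C@](C)(CC[C@@H]3Br)[C@@H]24)CC[C@@H]1Br | target

## Step count and least certain steps

Total: 24 steps. Longest linear sequence: 20 steps (steps 1–6, 8–20 and 24); steps 7 and 21–23 prepare the two side fragments 12 and 29.

**Step 23 (proposed new method).** The tertiary cation may lose a proton instead of being captured, or may re-close on oxygen so that 28 is only returned. The fallback uses known reactions, sets out from 28 and returns at 29. Mild aqueous acid hydrolyses 28 to (5S)-5-bromo-6-hydroxy-6-methylheptan-2-one F1. Concentrated HCl then exchanges the tertiary hydroxyl, with retention through the bromonium ion, to give (5S)-5-bromo-6-chloro-6-methylheptan-2-one F2. Kinetic enolisation with LiN(i-Pr)2 in the presence of Me3SiCl at −78 °C gives {[(5S)-5-bromo-6-chloro-6-methylhept-1-en-2-yl]oxy}trimethylsilane F3. TiCl4 in CH2Cl2 at −78 °C then ionises the tertiary chloride and closes the ring by α-tert-alkylation of the silyl enol ether, giving 29.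

**Step 10 (key step).** Three things may go wrong: poor facial selectivity, because the vinyl and silyloxymethyl groups on the allylic carbon differ only moderately in size; β-elimination of silanol from the enolised keto ester; and proton loss or acetate capture at the tertiary cation instead of lactone closure.

**Step 24 (union).** The alkyllithium may attack the lactone or exchange with a secondary bromide before it is transmetalated. Face selectivity at the ketone may also erode, because the chair of 29 with axial bromine is close in energy and would give the epimer at the carbinol carbon. That epimer differs in ring A geometry and should be separable. The fallback is a samarium Barbier reaction from 25 and 29 to 32: the two are mixed and treated with SmI2 (2.2 equiv) and NiI2 (cat.) in THF at 0 °C, so that the alkylsamarium is trapped by the ketone as it forms and no alkyllithium is present. No new compound is isolated. This fallback does not improve face selectivity.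

**Step 8 (aldol).** The lithium enolate of 12 may lose silanolate by β-elimination before it adds, giving ethyl acrylate. The fallback sets out from 10 and returns at 14. A Roskamp homologation with ethyl diazoacetate and SnCl2 (cat.) gives ethyl (6E,8R)-8-{[(tert-butyldiphenylsilyl)oxy]methyl}-6-methyl-3-oxodeca-6,9-dienoate F4. Aqueous formaldehyde with catalytic KHCO3 gives ethyl (6E,8R)-8-{[(tert-butyldiphenylsilyl)oxy]methyl}-2-(hydroxymethyl)-6-methyl-3-oxodeca-6,9-dienoate F5, which is silylated (TBSCl, imidazole) to 14.

## Further compounds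

F1 | step 23 | (5S)-5-bromo-6-hydroxy-6-methylheptan-2-one | CC(=O)CC[C@H](Br)C(C)(C)O
F2 | step 23 | (5S)-5-bromo-6-chloro-6-methylheptan-2-one | CC(=O)CC[C@H](Br)C(C)(C)Cl
F3 | step 23 | {[(5S)-5-bromo-6-chloro-6-methylhept-1-en-2-yl]oxy}trimethylsilane | C=C(CC[C@H](Br)C(C)(C)Cl)O[Si](C)(C)C
F0 | step 24 | none | none
F4 | step 8 | ethyl (6E,8R)-8-{[(tert-butyldiphenylsilyl)oxy]methyl}-6-methyl-3-oxodeca-6,9-dienoate | CCOC(=O)CC(=O)CC/C(C)=C/[C@H](CO[Si](c1ccccc1)(c1ccccc1)C(C)(C)C)C=C
F5 | step 8 | ethyl (6E,8R)-8-{[(tert-butyldiphenylsilyl)oxy]methyl}-2-(hydroxymethyl)-6-methyl-3-oxodeca-6,9-dienoate | CCOC(=O)C(CO)C(=O)CC/C(C)=C/[C@H](CO[Si](c1ccccc1)(c1ccccc1)C(C)(C)C)C=C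
A1 | alternative 1 | 9-bromo-6-methyl-10-oxo-11-oxatricyclo[4.3.2.0^{1,5}]undecane-4-carboxylic acid (tricyclic bromo lactone acid) | OC(=O)[C@@H]1CC[C@]23C(=O)O[C@](C)(CC[C@@H]2Br)[C@@H]13
A2 | alternative 2 | trans-fused bromocyclohexene angular carboxylic acid with silyloxymethyl and tertiary triethylsilyl ether | CC(C)(C)[Si](C)(C)OC[C@@H]1CC[C@]2(C(=O)O)[C@@H](Br)C=C[C@@](C)(O[Si](CC)(CC)CC)[C@@H]12
A3 | alternative 3 | cyclopentanecarbaldehyde with quaternary centre, adjacent CHBr (pivalate) and dioxolane | CC(C)(C)[Si](C)(C)OC[C@@H]1CC[C@](C=O)([C@@H](Br)COC(=O)C(C)(C)C)[C@H]1C2(C)OCCO2
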